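**Retrosynthetic overview**

- Feature used: rings A and B share the C5–C10 bond, quaternary C4 (bearing C18 and C19) lies next to C5, and C1 carries oxygen beside C2–C3. Ring A is therefore the cycloadduct of the 2-siloxydiene C10=C1(OSi)–C2=C3 with the Z-α-methyl enoate C5=C4, and ring B closes in the same event through the tether C9–C8–C6.
- After the cycloaddition: Saegusa oxidation to the Δ2-1-ketone, C19–O–C10 lactone by hypervalent-iodine oxidation of the dienol ether, β-face nucleophilic epoxidation, α-face hydride to the 1β-alcohol.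
- Before it: ring C by organocatalytic Michael addition and aldol condensation (sets C9), acetate arm on C8, conjugate propargylation anti to the C9 chain (quaternary C8), ketyl–alkyne closure of ring D (C13–C16).
- C6 is set by enamine-catalysed hydroxymethylation and relays to C5 and C4; Still–Gennari olefination gives the Z-enoate; the C9 arm becomes the vinyl ketone and then the silyl dienol ether.
- Ring order: C, then D, then A and B together, then the lactone and the oxirane.

Key step: step 16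

Assumption: locants are gibberellane locants and α/β refer to the customary gibberellin drawing with the 19,10-lactone on the α face; aldehyde 1 is taken as a catalogue compound; TBS = tert-butyldimethylsilyl, TBDPS = tert-butyldiphenylsilyl, TMS = trimethylsilyl.

Step 1
Reactants: 1 4-[(tert-butyldimethylsilyl)oxy]butanal; 2 but-3-en-2-one (methyl vinyl ketone)
Product: 3 (2S)-2-{2-[(tert-butyldimethylsilyl)oxy]ethyl}-5-oxohexanal
Conditions: (S)-α,α-diphenylprolinol methyl ether (5 mol%), ethyl 3,4-dihydroxybenzoate (20 mol%), neat, 4 °C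
Reagents that add atoms: none
Why: Enamine-catalysed asymmetric Michael addition of an aldehyde to a vinyl ketone, in which the diarylmethyl group of the (S)-catalyst shields one face of the E-enamine so that C9 should form with the S configuration that later becomes 9β-H.

Step 2
Reactants: 3 keto aldehyde
Product: 4 (4S)-4-{2-[(tert-butyldimethylsilyl)oxy]ethyl}cyclohex-2-en-1-one
Conditions: LiOH·H2O (cat.), i-PrOH, rt
Reagents that add atoms: none
Why: Intramolecular aldol condensation of the 1,5-keto aldehyde closes ring C (C14–C8) without a new stereocentre, the mild base being chosen so that C9 (γ to the new enone) should not epimerise.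

Step 3
Reactants: 4 enone; 5 tert-butyl[(1-methoxyethenyl)oxy]dimethylsilane
Product: 6 methyl 2-[(1S,6S)-3-(TBS-oxy)-6-(2-TBS-oxyethyl)cyclohex-2-en-1-yl]acetate
Conditions: MeCN, 55 °C
Reagents that add atoms: none
Why: Mukaiyama–Michael addition with silyl transfer should give the regiodefined silyl enol ether C13(OSi)=C14, the acetate unit (C6–C5) entering C8 anti to the C9 chain at a transient stereocentre that step 4 removes.

Step 4
Reactants: 6 silyl enol ether
Product: 7 methyl 2-[(6S)-6-{2-[(tert-butyldimethylsilyl)oxy]ethyl}-3-oxocyclohex-1-en-1-yl]acetate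
Conditions: Pd(OAc)2 (1.1 equiv), MeCN, 40 °C
Reagents that add atoms: none
Why: Saegusa–Ito oxidation, in which the palladium enolate at C14 loses H8 by β-hydride elimination to give the 3,4-disubstituted enone and leaves C9 untouched.

Step 5
Reactants: 7 enone; 8 tributyl(propa-1,2-dien-1-yl)stannane
Product: 9 methyl 2-[(1R,2S)-2-(2-TBS-oxyethyl)-5-oxo-1-(prop-2-yn-1-yl)cyclohexyl]acetate
Conditions: TiCl4, CH2Cl2, −78 °C
Reagents that add atoms: none
Why: Lewis-acid-promoted conjugate propargylation (SE2′ addition of an allenylstannane, a Hosomi–Sakurai-type reaction), in which allylic 1,2-strain places the C9 chain pseudoaxial and the nucleophile adds axially to C8 on the opposite face, so that the propargyl group (C15–C17) should be trans and the acetate arm cis to the C9 chain.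

Step 6
Reactants: 9 propargyl ketone
Product: 10 methyl 2-[(1R,2S,5S)-2-(2-TBS-oxyethyl)-5-hydroxy-6-methylidenebicyclo[3.2.1]octan-1-yl]acetate
Conditions: SmI2, HMPA, t-BuOH, THF, 0 °C
Reagents that add atoms: none
Why: Ketyl–alkyne reductive cyclisation (5-exo-dig radical addition), in which the samarium ketyl at C13 adds to C16 of the axial propargyl arm and the vinyl radical is reduced and protonated, giving ring D with the 16-methylidene and the tertiary 13-OH, the one-carbon bridge fixing C13.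

Step 7
Reactants: 10 hydroxy ester
Product: 11 2-[(1R,2S,5S)-2-(2-TBS-oxyethyl)-5-hydroxy-6-methylidenebicyclo[3.2.1]octan-1-yl]acetaldehyde
Conditions: i-Bu2AlH (2.2 equiv), CH2Cl2, −78 °C; aq. potassium sodium tartrate
Reagents that add atoms: none
Why: Partial hydride reduction of the methyl ester stops at the aldehyde because the aluminium hemiacetal is stable at −78 °C, one equivalent of hydride being used up by the tertiary alcohol.

Step 8
Reactants: 11 aldehyde; 12 formaldehyde (37% aqueous)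
Product: 13 (2S)-2-[(1S,2S,5S)-2-(2-TBS-oxyethyl)-5-hydroxy-6-methylidenebicyclo[3.2.1]octan-1-yl]-3-hydroxypropanal
Conditions: (R)-α,α-diphenylprolinol trimethylsilyl ether (20 mol%), toluene/pH 7 phosphate buffer, rt
Reagents that add atoms: none
Why: Enamine-catalysed α-hydroxymethylation (cross-aldol with formaldehyde), in which the (R)-catalyst shields one face of the E-enamine so that C7 should be attached to C6 with the S configuration under catalyst control, the three carbon substituents of quaternary C8 being of similar size.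

Step 9
Reactants: 13 hydroxy aldehyde (crude)
Product: 14 (2S)-3-[(tert-butyldiphenylsilyl)oxy]-2-[(1S,2S,5S)-2-(2-TBS-oxyethyl)-5-hydroxy-6-methylidenebicyclo[3.2.1]octan-1-yl]propanal
Conditions: TBDPSCl, imidazole, CH2Cl2, 0 °C
Reagents that add atoms: tert-butyl(chloro)diphenylsilane, CC(C)(C)[Si](Cl)(c1ccccc1)c1ccccc1
Why: Selective silylation of the primary alcohol (the bridgehead tertiary 13-OH is too hindered) caps O7 at once, which should prevent dehydration or retro-aldol loss of C7 and so preserve C6.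

Step 10
Reactants: 14 aldehyde; 15 methyl 2-[bis(2,2,2-trifluoroethoxy)phosphoryl]propanoate
Product: 16 methyl (2Z,4S)-5-(TBDPS-oxy)-4-[(1S,2S,5S)-2-(2-TBS-oxyethyl)-5-hydroxy-6-methylidenebicyclo[3.2.1]octan-1-yl]-2-methylpent-2-enoate
Conditions: KN(SiMe3)2, 18-crown-6, THF, −78 °C
Reagents that add atoms: none
Why: Still–Gennari olefination, whose trifluoroethyl phosphonate eliminates under kinetic control to give the Z-enoate (C19 cis to C6), the weakly basic phosphonate anion at −78 °C being expected to leave C6 and the free tertiary alcohol alone.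

Step 11
Reactants: 16 Z-enoate
Product: 17 methyl (2Z,4S)-5-(TBDPS-oxy)-4-[(1S,2S,5S)-5-hydroxy-2-(2-hydroxyethyl)-6-methylidenebicyclo[3.2.1]octan-1-yl]-2-methylpent-2-enoate (primary alcohol on the C9 arm)
Conditions: camphorsulfonic acid (cat.), MeOH/CH2Cl2, 0 °C
Reagents that add atoms: none
Why: Acid-catalysed methanolysis (chemoselective desilylation) removes the primary TBS ether much faster than the hindered TBDPS ether and touches no stereocentre.

Step 12
Reactants: 17 alcohol
Product: 18 methyl (2Z,4S)-5-(TBDPS-oxy)-4-[(1S,2S,5S)-5-hydroxy-6-methylidene-2-(2-oxoethyl)bicyclo[3.2.1]octan-1-yl]-2-methylpent-2-enoate (aldehyde on the C9 arm)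
Conditions: Dess–Martin periodinane, NaHCO3, CH2Cl2, 0 °C to rt
Reagents that add atoms: none
Why: Dess–Martin oxidation of the primary alcohol to the aldehyde, the tertiary 13-OH being unable to oxidise.

Step 13
Reactants: 18 aldehyde; 19 bromo(ethenyl)magnesium (vinylmagnesium bromide, 3 equiv)
Product: 20 methyl (2Z,4S)-5-(TBDPS-oxy)-4-[(1S,2S,5S)-5-hydroxy-2-(2-hydroxybut-3-en-1-yl)-6-methylidenebicyclo[3.2.1]octan-1-yl]-2-methylpent-2-enoate (allylic alcohol, both C1 epimers)
Conditions: THF, −78 °C; aq. NH4Cl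
Reagents that add atoms: none
Why: Grignard 1,2-addition to the aldehyde, much faster at −78 °C than attack on the hindered α-methyl enoate, forms the carbinol centre C1 unselectively, which is of no consequence because step 14 removes it.

Step 14
Reactants: 20 allylic alcohol
Product: 21 methyl (2Z,4S)-5-(TBDPS-oxy)-4-[(1S,2S,5S)-5-hydroxy-6-methylidene-2-(2-oxobut-3-en-1-yl)bicyclo[3.2.1]octan-1-yl]-2-methylpent-2-enoate (vinyl ketone)
Conditions: Dess–Martin periodinane, NaHCO3, CH2Cl2, 0 °C
Reagents that add atoms: none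
Why: Dess–Martin oxidation of the allylic alcohol under non-basic conditions should give the vinyl ketone without conjugate addition to it.

Step 15
Reactants: 21 vinyl ketone
Product: 22 methyl (2Z,4S)-5-(TBDPS-oxy)-4-[(1S,2S,5S)-5-(TBS-oxy)-2-[(1Z)-2-(TBS-oxy)buta-1,3-dien-1-yl]-6-methylidenebicyclo[3.2.1]octan-1-yl]-2-methylpent-2-enoate
Conditions: TBSOTf (3 equiv), Et3N, CH2Cl2, −78 to 0 °C
Reagents that add atoms: tert-butyldimethylsilyl trifluoromethanesulfonate, CC(C)(C)[Si](C)(C)OS(=O)(=O)C(F)(F)F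
Why: Soft enolisation and O-silylation of the vinyl ketone towards C10, its only α-CH2, should give the 2-siloxydiene as the Z-enol ether (C9 trans to C2), the excess reagent also silylating the tertiary 13-OH.

Step 16
Reactants: 22 triene
Product: 23 tetracyclic silyl enol ether: methyl 1,13-bis(TBS-oxy)-7-(TBDPS-oxy)-20-norgibberella-1,16-dien-19-oate (4α-CO2Me; 4β-Me; 5β-H; 6α-H; 9β-H; 10α-H as drawn)
Conditions: toluene (0.01 M), BHT (cat.), 160 °C, sealed tube
Reagents that add atoms: none
Why: Thermal concerted suprafacial [4+2] cycloaddition between the electron-rich diene C10=C1(OSi)–C2=C3 and the Z-α-methyl enoate C5=C4 forms C5–C10 and C3–C4, the closest known reaction type being the type-1 intramolecular Diels–Alder reaction of 1,3,8-nonatrienes whose diene is a 2-silyloxybutadiene. Ring A closes as the six-membered cycloadduct ring and ring B as a five-membered ring in the fused mode through the three-atom tether C9–C8–C6, whose ends are held cis on ring C. C4 is set relative to C5 by the Z geometry of the enoate (C18 cis to H5, C19 on the α face), and C5 is set relative to C6 by allylic 1,3-strain: the cis ester forces H6 into the alkene plane, C7 and C8 then lie on opposite faces, and the diene, which is tied to C8, must add anti to C7. C10 follows from the endo or exo mode and is drawn as 10α-H, but either epimer serves because C10 becomes trigonal again in step 19. The step needs regioselectivity and π-facial selectivity; the first is secured by the tether together with the match of the nucleophilic diene terminus C10 with the enoate β-carbon C5, the second by the C6 stereocentre together with the Z-ester.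

Step 17
Reactants: 23 silyl enol ether
Product: 24 methyl 13-(TBS-oxy)-7-(TBDPS-oxy)-1-oxo-20-norgibberella-2,16-dien-19-oate
Conditions: Pd(OAc)2 (1.2 equiv), MeCN, rt to 40 °C
Reagents that add atoms: none
Why: Saegusa–Ito oxidation of the C1 silyl enol ether, in which β-hydride elimination can only involve C3, gives the Δ2-1-ketone and makes H10 the only enolisable hydrogen.

Step 18
Reactants: 24 enone ester
Product: 25 13-(TBS-oxy)-7-(TBDPS-oxy)-1-oxo-20-norgibberella-2,16-dien-19-oic acid
Conditions: LiI, pyridine, reflux; aq. HCl work-up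
Reagents that add atoms: none
Why: SN2 dealkylation of the hindered methyl ester by iodide at the methyl carbon avoids the shielded C19 carbonyl, and iodide adds to the enone only reversibly.

Step 19
Reactants: 25 enone acid
Product: 27 enone lactone: 13-(TBS-oxy)-7-(TBDPS-oxy)-1-oxo-20-norgibberella-2,16-dien-19-oic acid 19,10-lactone, via silyl dienol ether silyl ester 26 (not isolated)
Conditions: Me3SiOTf, Et3N, CH2Cl2, 0 °C; salts filtered off; then PhIO, BF3·OEt2, CH2Cl2, −78 to −40 °C
Reagents that add atoms: none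
Why: Hypervalent-iodine α-oxidation of a ketone with internal carboxylate capture (oxidative lactonisation of a 5-oxo acid), in which the cross-conjugated silyl dienol ether C1(OSi)=C10 is taken up by the BF3-activated iodosylbenzene and the C19 carboxylate, held on the α face at C4, attacks C10 with loss of iodobenzene to close the γ-lactone, so that the C10–O bond should be α whatever the ring fusion of 23 was.

Step 20
Reactants: 27 bis-silyl enone lactone
Product: 28 7,13-dihydroxy-1-oxo-20-norgibberella-2,16-dien-19-oic acid 19,10-lactone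
Conditions: HF·pyridine, pyridine/THF, 0 °C to rt
Reagents that add atoms: none
Why: Fluoride-mediated desilylation removes the primary TBDPS ether at O7 and the tertiary TBS ether at O13 in one operation, the enone lactone being stable to these conditions.

Step 21
Reactants: 28 diol
Product: 29 13-hydroxy-1-oxo-20-norgibberella-2,16-diene-7,19-dioic acid 19,10-lactone
Conditions: TEMPO (cat.), PhI(OAc)2, MeCN/H2O, rt
Reagents that add atoms: water, O
Why: Oxoammonium-catalysed oxidation takes the primary alcohol through the aldehyde hydrate to the C7 acid while the tertiary 13-OH cannot react, and C6 should hold because C7 trans to C4 on ring B is also the less strained arrangement.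

Step 22
Reactants: 29 enone acid
Product: 30 2β,3β-epoxy-13-hydroxy-1-oxo-20-norgibberell-16-ene-7,19-dioic acid 19,10-lactone
Conditions: t-BuOOH, DBU (3 equiv), CH2Cl2, 0 °C to rt
Reagents that add atoms: tert-butyl hydroperoxide, CC(C)(C)OO
Why: Weitz–Scheffer nucleophilic epoxidation, in which the hydroperoxide anion should add to C3 on the β face, away from the lactone bridge that covers the α face, the enolate then closing the oxirane on the same face.

Step 23
Reactants: 30 epoxy ketone
Product: 31 the target gibberellin (2β,3β-epoxy-1β,13-dihydroxy-20-norgibberell-16-ene-7,19-dioic acid 19,10-lactone)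
Conditions: K[s-Bu3BH] (2.5 equiv), THF, −78 °C; aq. NH4Cl, then pH 3
Reagents that add atoms: none
Why: Ketone reduction by a bulky trialkylborohydride, for which attack on C1 from the β face is blocked by the neighbouring oxirane oxygen and by the C9/C11 flank of ring C, so that hydride should arrive from the α side and give the 1β-alcohol cis to the epoxide, while carboxylate, lactone and oxirane are not reduced at −78 °C.

**Compound list**

1 | 4-[(tert-butyldimethylsilyl)oxy]butanal | O=CCCCO[Si](C)(C)C(C)(C)C | starting material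
2 | but-3-en-2-one | CC(=O)C=C | starting material
3 | (2S)-2-{2-[(tert-butyldimethylsilyl)oxy]ethyl}-5-oxohexanal | O=C[C@H](CCO[Si](C)(C)C(C)(C)C)CCC(C)=O | intermediate
4 | (4S)-4-{2-[(tert-butyldimethylsilyl)oxy]ethyl}cyclohex-2-en-1-one | O=C1C=C[C@H](CCO[Si](C)(C)C(C)(C)C)CC1 | intermediate
5 | tert-butyl[(1-methoxyethenyl)oxy]dimethylsilane | C=C(OC)O[Si](C)(C)C(C)(C)C | starting material
6 | methyl 2-[(1S,6S)-3-[(tert-butyldimethylsilyl)oxy]-6-{2-[(tert-butyldimethylsilyl)oxy]ethyl}cyclohex-2-en-1-yl]acetate | COC(=O)C[C@@H]1C=C(O[Si](C)(C)C(C)(C)C)CC[C@H]1CCO[Si](C)(C)C(C)(C)C | intermediate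
7 | methyl 2-[(6S)-6-{2-[(tert-butyldimethylsilyl)oxy]ethyl}-3-oxocyclohex-1-en-1-yl]acetate | COC(=O)CC1=CC(=O)CC[C@H]1CCO[Si](C)(C)C(C)(C)C | intermediate
8 | tributyl(propa-1,2-dien-1-yl)stannane | C=C=C[Sn](CCCC)(CCCC)CCCC | starting material
9 | methyl 2-[(1R,2S)-2-{2-[(tert-butyldimethylsilyl)oxy]ethyl}-5-oxo-1-(prop-2-yn-1-yl)cyclohexyl]acetate | C#CC[C@]1(CC(=O)OC)CC(=O)CC[C@H]1CCO[Si](C)(C)C(C)(C)C | intermediate
10 | methyl 2-[(1R,2S,5S)-2-{2-[(tert-butyldimethylsilyl)oxy]ethyl}-5-hydroxy-6-methylidenebicyclo[3.2.1]octan-1-yl]acetate | C=C1C[C@]2(CC(=O)OC)C[C@@]1(O)CC[C@H]2CCO[Si](C)(C)C(C)(C)C | intermediate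
11 | 2-[(1R,2S,5S)-2-{2-[(tert-butyldimethylsilyl)oxy]ethyl}-5-hydroxy-6-methylidenebicyclo[3.2.1]octan-1-yl]acetaldehyde | C=C1C[C@]2(CC=O)C[C@@]1(O)CC[C@H]2CCO[Si](C)(C)C(C)(C)C | intermediate
12 | formaldehyde | C=O | starting material
13 | (2S)-2-[(1S,2S,5S)-2-{2-[(tert-butyldimethylsilyl)oxy]ethyl}-5-hydroxy-6-methylidenebicyclo[3.2.1]octan-1-yl]-3-hydroxypropanal | C=C1C[C@]2([C@@H](CO)C=O)C[C@@]1(O)CC[C@H]2CCO[Si](C)(C)C(C)(C)C | intermediate
14 | (2S)-3-[(tert-butyldiphenylsilyl)oxy]-2-[(1S,2S,5S)-2-{2-[(tert-butyldimethylsilyl)oxy]ethyl}-5-hydroxy-6-methylidenebicyclo[3.2.1]octan-1-yl]propanal | C=C1C[C@]2([C@@H](CO[Si](c3ccccc3)(c3ccccc3)C(C)(C)C)C=O)C[C@@]1(O)CC[C@H]2CCO[Si](C)(C)C(C)(C)C | intermediate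
15 | methyl 2-[bis(2,2,2-trifluoroethoxy)phosphoryl]propanoate | CC(C(=O)OC)P(=O)(OCC(F)(F)F)OCC(F)(F)F | starting material
16 | methyl (2Z,4S)-5-[(tert-butyldiphenylsilyl)oxy]-4-[(1S,2S,5S)-2-{2-[(tert-butyldimethylsilyl)oxy]ethyl}-5-hydroxy-6-methylidenebicyclo[3.2.1]octan-1-yl]-2-methylpent-2-enoate | C=C1C[C@]2([C@@H](CO[Si](c3ccccc3)(c3ccccc3)C(C)(C)C)/C=C(/C)C(=O)OC)C[C@@]1(O)CC[C@H]2CCO[Si](C)(C)C(C)(C)C | intermediate
17 | methyl (2Z,4S)-5-[(tert-butyldiphenylsilyl)oxy]-4-[(1S,2S,5S)-5-hydroxy-2-(2-hydroxyethyl)-6-methylidenebicyclo[3.2.1]octan-1-yl]-2-methylpent-2-enoate | C=C1C[C@]2([C@@H](CO[Si](c3ccccc3)(c3ccccc3)C(C)(C)C)/C=C(/C)C(=O)OC)C[C@@]1(O)CC[C@H]2CCO | intermediate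
18 | methyl (2Z,4S)-5-[(tert-butyldiphenylsilyl)oxy]-4-[(1S,2S,5S)-5-hydroxy-6-methylidene-2-(2-oxoethyl)bicyclo[3.2.1]octan-1-yl]-2-methylpent-2-enoate | C=C1C[C@]2([C@@H](CO[Si](c3ccccc3)(c3ccccc3)C(C)(C)C)/C=C(/C)C(=O)OC)C[C@@]1(O)CC[C@H]2CC=O | intermediate
19 | bromo(ethenyl)magnesium | C=C[Mg]Br | starting material
20 | methyl (2Z,4S)-5-[(tert-butyldiphenylsilyl)oxy]-4-[(1S,2S,5S)-5-hydroxy-2-(2-hydroxybut-3-en-1-yl)-6-methylidenebicyclo[3.2.1]octan-1-yl]-2-methylpent-2-enoate (both carbinol epimers) | C=C1C[C@]2([C@@H](CO[Si](c3ccccc3)(c3ccccc3)C(C)(C)C)/C=C(/C)C(=O)OC)C[C@@]1(O)CC[C@H]2CC(O)C=C | intermediate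
21 | methyl (2Z,4S)-5-[(tert-butyldiphenylsilyl)oxy]-4-[(1S,2S,5S)-5-hydroxy-6-methylidene-2-(2-oxobut-3-en-1-yl)bicyclo[3.2.1]octan-1-yl]-2-methylpent-2-enoate | C=C1C[C@]2([C@@H](CO[Si](c3ccccc3)(c3ccccc3)C(C)(C)C)/C=C(/C)C(=O)OC)C[C@@]1(O)CC[C@H]2CC(=O)C=C | intermediate
22 | methyl (2Z,4S)-5-[(tert-butyldiphenylsilyl)oxy]-4-[(1S,2S,5S)-5-[(tert-butyldimethylsilyl)oxy]-2-{(1Z)-2-[(tert-butyldimethylsilyl)oxy]buta-1,3-dien-1-yl}-6-methylidenebicyclo[3.2.1]octan-1-yl]-2-methylpent-2-enoate | C=C1C[C@]2([C@@H](CO[Si](c3ccccc3)(c3ccccc3)C(C)(C)C)/C=C(/C)C(=O)OC)C[C@@]1(O[Si](C)(C)C(C)(C)C)CC[C@H]2/C=C(\O[Si](C)(C)C(C)(C)C)C=C | intermediate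
23 | methyl 1,13-bis[(tert-butyldimethylsilyl)oxy]-7-[(tert-butyldiphenylsilyl)oxy]-20-norgibberella-1,16-dien-19-oate (10α-H drawn) | C=C1C[C@]23C[C@@]1(O[Si](C)(C)C(C)(C)C)CC[C@H]2[C@@H]4C(O[Si](C)(C)C(C)(C)C)=CC[C@@](C)(C(=O)OC)[C@H]4[C@@H]3CO[Si](c5ccccc5)(c5ccccc5)C(C)(C)C | intermediate
24 | methyl 13-[(tert-butyldimethylsilyl)oxy]-7-[(tert-butyldiphenylsilyl)oxy]-1-oxo-20-norgibberella-2,16-dien-19-oate | C=C1C[C@]23C[C@@]1(O[Si](C)(C)C(C)(C)C)CC[C@H]2[C@@H]4C(=O)C=C[C@@](C)(C(=O)OC)[C@H]4[C@@H]3CO[Si](c5ccccc5)(c5ccccc5)C(C)(C)C | intermediate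
25 | 13-[(tert-butyldimethylsilyl)oxy]-7-[(tert-butyldiphenylsilyl)oxy]-1-oxo-20-norgibberella-2,16-dien-19-oic acid | C=C1C[C@]23C[C@@]1(O[Si](C)(C)C(C)(C)C)CC[C@H]2[C@@H]4C(=O)C=C[C@@](C)(C(=O)O)[C@H]4[C@@H]3CO[Si](c5ccccc5)(c5ccccc5)C(C)(C)C | intermediate
26 | trimethylsilyl 13-[(tert-butyldimethylsilyl)oxy]-7-[(tert-butyldiphenylsilyl)oxy]-1-[(trimethylsilyl)oxy]-20-norgibberella-1(10),2,16-trien-19-oate | C=C1C[C@]23C[C@@]1(O[Si](C)(C)C(C)(C)C)CC[C@H]2C4=C(O[Si](C)(C)C)C=C[C@@](C)(C(=O)O[Si](C)(C)C)[C@H]4[C@@H]3CO[Si](c5ccccc5)(c5ccccc5)C(C)(C)C | intermediate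
27 | 13-[(tert-butyldimethylsilyl)oxy]-7-[(tert-butyldiphenylsilyl)oxy]-1-oxo-20-norgibberella-2,16-dien-19-oic acid 19,10-lactone | C=C1C[C@]23C[C@@]1(O[Si](C)(C)C(C)(C)C)CC[C@H]2[C@@]12OC(=O)[C@@](C)([C@H]1[C@@H]3CO[Si](c4ccccc4)(c4ccccc4)C(C)(C)C)C=CC2=O | intermediate
28 | 7,13-dihydroxy-1-oxo-20-norgibberella-2,16-dien-19-oic acid 19,10-lactone | C=C1C[C@]23C[C@@]1(O)CC[C@H]2[C@@]12OC(=O)[C@@](C)([C@H]1[C@@H]3CO)C=CC2=O | intermediate
29 | 13-hydroxy-1-oxo-20-norgibberella-2,16-diene-7,19-dioic acid 19,10-lactone | C=C1C[C@]23C[C@@]1(O)CC[C@H]2[C@@]12OC(=O)[C@@](C)([C@H]1[C@@H]3C(=O)O)C=CC2=O | intermediate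
30 | 2β,3β-epoxy-13-hydroxy-1-oxo-20-norgibberell-16-ene-7,19-dioic acid 19,10-lactone | C=C1C[C@]23C[C@@]1(O)CC[C@H]2[C@@]12OC(=O)[C@@](C)([C@H]1[C@@H]3C(=O)O)[C@H]1O[C@H]1C2=O | intermediate
31 | target gibberellin (2β,3β-epoxy-1β,13-dihydroxy-20-norgibberell-16-ene-7,19-dioic acid 19,10-lactone) | C=C1C[C@]23C[C@@]1(O)CC[C@H]2[C@@]12OC(=O)[C@@](C)([C@H]1[C@@H]3C(=O)O)[C@H]1O[C@H]1[C@H]2O | target

**Totals and risks**

Total step count: 23. Longest linear sequence: 23 steps (1 to 31).

Steps most likely to fail: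

1. Step 16. The trisubstituted Z-enoate may cycloadd so slowly that the silyl dienol ether is lost by hydrolysis or polymerisation, or the Z-enoate may isomerise at the temperature needed. The fallback forms the same two bonds stepwise by an anionic intramolecular double Michael addition. It sets out from vinyl ketone 21: LiN(SiMe3)2 (2.1 equiv) in THF at −78 to 0 °C forms the C10 enolate, which should add to C5 of the enoate under the same allylic-strain control, and the resulting ester enolate should close onto C3 of the vinyl ketone. This would give methyl 7-[(tert-butyldiphenylsilyl)oxy]-13-hydroxy-1-oxo-20-norgibberell-16-en-19-oate F1. Kinetic enolisation of F1 towards C2 with LiN(i-Pr)2 (excess) and trapping with TBSOTf, which also silylates O13, comes back to the route at 23. The configuration at C4 is then set in the ring closure and no longer by the alkene geometry, so it would have to be verified.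

2. Step 19. The oxidised dienol ether may lose H5 or H9 to give a dienone, or the oxidant may attack the 16-ene, before the C19 carboxyl is captured at C10. The fallback separates halogenation from ring closure. It sets out from acid 25: the dienol ether 26 is made as before and brominated at C10 with N-bromosuccinimide in THF at −78 °C, giving after aqueous work-up 10-bromo-13-[(tert-butyldimethylsilyl)oxy]-7-[(tert-butyldiphenylsilyl)oxy]-1-oxo-20-norgibberella-2,16-dien-19-oic acid F2 as C10 epimers. AgOTf and 2,6-lutidine in CH2Cl2 should then abstract bromide from the tertiary α-bromo ketone; the carboxyl on the α face should close the lactone by backside displacement of the β-bromide, and the α-bromide should follow through silver-assisted ionisation, coming back at 27.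

3. Step 8. Enamine formation from the neopentyl-type aldehyde may be slow, the facial preference of the catalyst may be eroded by the neighbouring quaternary C8, and the β-hydroxy aldehyde may dehydrate or epimerise at C6 before it is silylated. The fallback uses an oxazolidinone auxiliary and sets out from ester 10. LiOH in THF/H2O, followed by careful acidification with aq. HCl, gives 2-[(1R,2S,5S)-2-{2-[(tert-butyldimethylsilyl)oxy]ethyl}-5-hydroxy-6-methylidenebicyclo[3.2.1]octan-1-yl]acetic acid F3. Pivaloyl chloride/Et3N, then (R)-4-benzyl-1,3-oxazolidin-2-one and LiCl, give (4R)-4-benzyl-3-{2-[(1R,2S,5S)-2-{2-[(tert-butyldimethylsilyl)oxy]ethyl}-5-hydroxy-6-methylidenebicyclo[3.2.1]octan-1-yl]acetyl}-1,3-oxazolidin-2-one F4. The chlorotitanium enolate (TiCl4, i-Pr2NEt, CH2Cl2, −20 °C) with s-trioxane and TiCl4 should give (4R)-4-benzyl-3-{(2S)-2-[(1S,2S,5S)-2-{2-[(tert-butyldimethylsilyl)oxy]ethyl}-5-hydroxy-6-methylidenebicyclo[3.2.1]octan-1-yl]-3-hydroxypropanoyl}-1,3-oxazolidin-2-one F5, with C6 set by the auxiliary through the chelated Z-enolate. TBDPSCl/imidazole then gives the tert-butyldiphenylsilyl ether of that imide F6. LiBH4 in Et2O with a little water removes the auxiliary and gives (2R)-3-[(tert-butyldiphenylsilyl)oxy]-2-[(1S,2S,5S)-2-{2-[(tert-butyldimethylsilyl)oxy]ethyl}-5-hydroxy-6-methylidenebicyclo[3.2.1]octan-1-yl]propan-1-ol F7, and Dess–Martin oxidation of F7 comes back to the route at 14.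

**Further compounds**

F1 | step 16 | methyl 7-[(tert-butyldiphenylsilyl)oxy]-13-hydroxy-1-oxo-20-norgibberell-16-en-19-oate (10α-H drawn) | C=C1C[C@]23C[C@@]1(O)CC[C@H]2[C@@H]4C(=O)CC[C@@](C)(C(=O)OC)[C@H]4[C@@H]3CO[Si](c5ccccc5)(c5ccccc5)C(C)(C)C
F2 | step 19 | 10-bromo-13-[(tert-butyldimethylsilyl)oxy]-7-[(tert-butyldiphenylsilyl)oxy]-1-oxo-20-norgibberella-2,16-dien-19-oic acid (C10 epimers) | C=C1C[C@]23C[C@@]1(O[Si](C)(C)C(C)(C)C)CC[C@H]2C4(Br)C(=O)C=C[C@@](C)(C(=O)O)[C@H]4[C@@H]3CO[Si](c5ccccc5)(c5ccccc5)C(C)(C)C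
F3 | step 8 | 2-[(1R,2S,5S)-2-{2-[(tert-butyldimethylsilyl)oxy]ethyl}-5-hydroxy-6-methylidenebicyclo[3.2.1]octan-1-yl]acetic acid | C=C1C[C@]2(CC(=O)O)C[C@@]1(O)CC[C@H]2CCO[Si](C)(C)C(C)(C)C
F4 | step 8 | (4R)-4-benzyl-3-{2-[(1R,2S,5S)-2-{2-[(tert-butyldimethylsilyl)oxy]ethyl}-5-hydroxy-6-methylidenebicyclo[3.2.1]octan-1-yl]acetyl}-1,3-oxazolidin-2-one | C=C1C[C@]2(CC(=O)N3[C@H](Cc4ccccc4)COC3=O)C[C@@]1(O)CC[C@H]2CCO[Si](C)(C)C(C)(C)C
F5 | step 8 | (4R)-4-benzyl-3-{(2S)-2-[(1S,2S,5S)-2-{2-[(tert-butyldimethylsilyl)oxy]ethyl}-5-hydroxy-6-methylidenebicyclo[3.2.1]octan-1-yl]-3-hydroxypropanoyl}-1,3-oxazolidin-2-one | C=C1C[C@]2([C@@H](CO)C(=O)N3[C@H](Cc4ccccc4)COC3=O)C[C@@]1(O)CC[C@H]2CCO[Si](C)(C)C(C)(C)C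
F6 | step 8 | (4R)-4-benzyl-3-{(2S)-3-[(tert-butyldiphenylsilyl)oxy]-2-[(1S,2S,5S)-2-{2-[(tert-butyldimethylsilyl)oxy]ethyl}-5-hydroxy-6-methylidenebicyclo[3.2.1]octan-1-yl]propanoyl}-1,3-oxazolidin-2-one | C=C1C[C@]2([C@@H](CO[Si](c5ccccc5)(c5ccccc5)C(C)(C)C)C(=O)N3[C@H](Cc4ccccc4)COC3=O)C[C@@]1(O)CC[C@H]2CCO[Si](C)(C)C(C)(C)C
F7 | step 8 | (2R)-3-[(tert-butyldiphenylsilyl)oxy]-2-[(1S,2S,5S)-2-{2-[(tert-butyldimethylsilyl)oxy]ethyl}-5-hydroxy-6-methylidenebicyclo[3.2.1]octan-1-yl]propan-1-ol | C=C1C[C@]2([C@@H](CO[Si](c3ccccc3)(c3ccccc3)C(C)(C)C)CO)C[C@@]1(O)CC[C@H]2CCO[Si](C)(C)C(C)(C)C
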